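**Retrosynthetic overview**
- The target 24 comes from 5-fluoroflavone 22 by exchanging the C5 fluorine, ortho/peri to the C4 carbonyl, for hydroxyl.
- 22 comes from aryne 18 (C4a≡C8a of ring A) and enol-ether acid 17: one operation forms O1–C8a, C4–C4a and O1–C2 and closes ring C, the only ring made (rings A and B are bought).
- The feature the plan rests on: C4a and C8a are adjacent ring A carbons carrying the C4 acyl carbon and O1, flanked by C8 (OMe) and by C5, whose hydroxyl is worn as fluorine to polarize the aryne.
- Aryne precursor 11 comes from 5-fluoro-o-vanillin 1 by methylation, Baeyer–Villiger oxidation, carbamate-directed silylation between O and F, and triflation.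
- Acid 17 comes from 2,4-dimethoxybenzoyl chloride 12 and methyl methoxyacetate 13 by C-acylation, enol O-methylation and saponification.

Key step: step 9

Remark on the chemistry: the acid chloride 12 is used instead of the methyl ester, because the electron-rich ester is too weak an electrophile for a clean crossed Claisen; 16, 17, 19 and 20 are drawn as Z isomers, but the E isomers or a mixture would serve equally, since the alkene geometry disappears on ring closure.

**Route**

Step 1
Reactants: 1 5-fluoro-2-hydroxy-3-methoxybenzaldehyde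
Product: 2 5-fluoro-2,3-dimethoxybenzaldehyde
Conditions: MeI, K2CO3, DMF, rt
Reagents that add atoms: iodomethane, CI
Why: Williamson O-methylation of the only acidic site, the phenol, should proceed cleanly beside the aldehyde.

Step 2
Reactants: 2 5-fluoro-2,3-dimethoxybenzaldehyde
Product: 4 5-fluoro-2,3-dimethoxyphenol, via aryl formate 3 (not isolated)
Conditions: mCPBA, CH2Cl2, 40 °C; then K2CO3 (cat.), MeOH, rt
Reagents that add atoms: 3-chloroperoxybenzoic acid, OOC(=O)c1cccc(Cl)c1
Why: In this Baeyer–Villiger (Dakin-type) oxidation the ring carbon, made migration-prone by the ortho methoxy group, should shift to oxygen, and the labile formate is methanolysed in the same flask.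

Step 3
Reactants: 4 5-fluoro-2,3-dimethoxyphenol
Product: 5 5-fluoro-2,3-dimethoxyphenyl N-isopropylcarbamate
Conditions: i-PrNCO, Et3N (cat.), CH2Cl2, rt
Reagents that add atoms: isopropyl isocyanate, CC(C)N=C=O
Why: Base-catalysed addition of the phenol to the isocyanate should give the secondary carbamate, a strong ortho-directing group that is later removable under mild base.

Step 4
Reactants: 5 5-fluoro-2,3-dimethoxyphenyl N-isopropylcarbamate
Product: 9 3-fluoro-5,6-dimethoxy-2-(trimethylsilyl)phenyl N-isopropylcarbamate, via N-silyl carbamate 6 (not isolated), via aryllithium 7 (not isolated), via N-silyl C-silyl carbamate 8 (not isolated)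
Conditions: t-BuMe2SiOTf, TMEDA, Et2O, 0 °C to rt; then n-BuLi, TMEDA, −78 °C; then Me3SiCl, −78 °C to rt; aq. NaHSO4
Reagents that add atoms: chlorotrimethylsilane, C[Si](C)(C)Cl
Why: In this directed ortho-metalation the N-silylated carbamate and the flanking fluorine together should steer n-BuLi to the CH between them (the future C4a) rather than to the CH between fluorine and methoxy; Me3SiCl traps the aryllithium at −78 °C before LiF loss or anionic Fries shift, and the N–Si bond falls off on acidic work-up.

Step 5
Reactants: 9 3-fluoro-5,6-dimethoxy-2-(trimethylsilyl)phenyl N-isopropylcarbamate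
Product: 11 3-fluoro-5,6-dimethoxy-2-(trimethylsilyl)phenyl trifluoromethanesulfonate, via silylphenol 10 (not isolated)
Conditions: Et2NH, DBU, MeCN, 40 °C; then PhNTf2, rt
Reagents that add atoms: N-phenylbis(trifluoromethanesulfonimide), O=S(=O)(N(c1ccccc1)S(=O)(=O)C(F)(F)F)C(F)(F)F
Why: E1cB cleavage of the N–H carbamate (the isocyanate is trapped by Et2NH) should release the phenoxide, which is O-sulfonylated in the same flask by the mild triflating agent without touching the aryl–silicon bond.

Step 6
Reactants: 12 2,4-dimethoxybenzoyl chloride, 13 methyl methoxyacetate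
Product: 15 methyl 3-(2,4-dimethoxyphenyl)-2-methoxy-3-oxopropanoate (racemic), via lithium enolate 14 (not isolated)
Conditions: 13 (2.1 equiv), LiN(i-Pr)2 (2.1 equiv), THF, −78 °C; then 12 (1.0 equiv), −78 to −40 °C; aq. NH4Cl
Reagents that add atoms: none
Why: C-acylation of the preformed lithium ester enolate by the acid chloride (crossed Claisen-type condensation) should give the β-keto ester, the second equivalent of enolate taking up its acidic proton so that over-acylation is avoided.

Step 7
Reactants: 15 methyl 3-(2,4-dimethoxyphenyl)-2-methoxy-3-oxopropanoate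
Product: 16 methyl (Z)-3-(2,4-dimethoxyphenyl)-2,3-dimethoxyprop-2-enoate
Conditions: Cs2CO3, Me2SO4, DMF, 0 °C to rt
Reagents that add atoms: dimethyl sulfate, COS(=O)(=O)OC
Why: O-alkylation of the dissociated cesium enolate by the hard electrophile Me2SO4 in a dipolar aprotic solvent should be favoured over C-alkylation at the hindered, fully substituted α-carbon; the Z isomer drawn is the one expected from the open (W-shaped) enolate.

Step 8
Reactants: 16 methyl (Z)-3-(2,4-dimethoxyphenyl)-2,3-dimethoxyprop-2-enoate
Product: 17 (Z)-3-(2,4-dimethoxyphenyl)-2,3-dimethoxyprop-2-enoic acid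
Conditions: LiOH, THF/MeOH/H2O, 50 °C; then 1 M HCl to pH 3, 0 °C
Reagents that add atoms: lithium hydroxide, [Li+].[OH-]
Why: Saponification of the ester should proceed without loss of the push-pull β-methoxy enol ether, which resists both hydroxide and brief cold acidification.

Step 9
Reactants: 11 3-fluoro-5,6-dimethoxy-2-(trimethylsilyl)phenyl trifluoromethanesulfonate (1.5 equiv), 17 (Z)-3-(2,4-dimethoxyphenyl)-2,3-dimethoxyprop-2-enoic acid
Product: 22 2-(2,4-dimethoxyphenyl)-5-fluoro-3,7,8-trimethoxy-4H-chromen-4-one, via aryne 18 (not isolated), via C4a aryl anion 19 (not isolated), via acylphenoxide 20 (not isolated), via 2-methoxychromanone enolate 21 (not isolated)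
Conditions: CsF (4 equiv), THF, 125 °C, sealed tube
Reagents that add atoms: none
Why: Proposed new method: CsF removes the silyl group of 11 and triflate leaves, giving aryne 18 across C4a–C8a; the cesium carboxylate of 17 should add through oxygen at C8a, because the C5 fluorine polarizes the strained bond so that negative charge develops at C4a beside it (19), and this anion then takes the acyl group from oxygen in a 1,3 O-to-C shift to give phenoxide 20. The phenoxide oxygen closes ring C by 6-endo-trig conjugate addition at the methoxy-bearing C2 (enolate 21) followed by E1cB loss of methoxide, so that O1–C8a, C4–C4a and O1–C2 are formed in one flask. The closest known reaction type is the CsF-induced insertion of arynes into the C–O bond of carboxylic acids in hot THF, which gives ortho-hydroxyaryl ketones and, from unsaturated acids, chromanones by oxa-Michael closure; new here are the fluorine-controlled regiochemistry on a 3-fluoro-6-methoxy aryne and the addition–elimination that delivers the chromone directly. No stereocenter is formed, and the alkene geometry of 17 is erased in 21. The step needs oxygen attack at C8a rather than C4a; the inductive pull of fluorine, stronger than that of the C8 methoxy, secures this only in part (the C7 methoxy pulls weakly the other way), so chromatographic removal of a regioisomeric flavone is planned for.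

Step 10
Reactants: 22 2-(2,4-dimethoxyphenyl)-5-fluoro-3,7,8-trimethoxy-4H-chromen-4-one
Product: 24 5-hydroxy-3,7,8,2',4'-pentamethoxyflavone, via sulfonylethyl ether 23 (not isolated)
Conditions: MeSO2CH2CH2OH, NaH, DMF, 0 °C to rt; then 1 M HCl
Reagents that add atoms: 2-(methylsulfonyl)ethanol, CS(=O)(=O)CCO
Why: SNAr of the C5 fluoride, activated by the ortho/peri C4 carbonyl and assisted by sodium chelation, by the alkoxide should be followed in the same flask by base-induced β-elimination (E1cB) of methyl vinyl sulfone from ether 23, freeing the chelated 5-phenoxide without the use of hydroxide, which would open the pyranone.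

**Compound list**
1 | 5-fluoro-2-hydroxy-3-methoxybenzaldehyde | COc1cc(F)cc(C=O)c1O | starting material
2 | 5-fluoro-2,3-dimethoxybenzaldehyde | COc1cc(F)cc(C=O)c1OC | intermediate
3 | 5-fluoro-2,3-dimethoxyphenyl formate | COc1cc(F)cc(OC=O)c1OC | intermediate (not isolated)
4 | 5-fluoro-2,3-dimethoxyphenol | COc1cc(F)cc(O)c1OC | intermediate
5 | 5-fluoro-2,3-dimethoxyphenyl N-isopropylcarbamate | COc1cc(F)cc(OC(=O)NC(C)C)c1OC | intermediate
6 | 5-fluoro-2,3-dimethoxyphenyl N-(tert-butyldimethylsilyl)-N-isopropylcarbamate | COc1cc(F)cc(OC(=O)N(C(C)C)[Si](C)(C)C(C)(C)C)c1OC | intermediate (not isolated)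
7 | [2-fluoro-4,5-dimethoxy-6-(N-silyl-N-isopropylcarbamoyloxy)phenyl]lithium, lithium on the carbon between F and the carbamate oxygen | COc1cc(F)c([Li])c(OC(=O)N(C(C)C)[Si](C)(C)C(C)(C)C)c1OC | intermediate (not isolated)
8 | 3-fluoro-5,6-dimethoxy-2-(trimethylsilyl)phenyl N-(tert-butyldimethylsilyl)-N-isopropylcarbamate | COc1cc(F)c([Si](C)(C)C)c(OC(=O)N(C(C)C)[Si](C)(C)C(C)(C)C)c1OC | intermediate (not isolated)
9 | 3-fluoro-5,6-dimethoxy-2-(trimethylsilyl)phenyl N-isopropylcarbamate | COc1cc(F)c([Si](C)(C)C)c(OC(=O)NC(C)C)c1OC | intermediate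
10 | 3-fluoro-5,6-dimethoxy-2-(trimethylsilyl)phenol (present as its DBU salt) | COc1cc(F)c([Si](C)(C)C)c(O)c1OC | intermediate (not isolated)
11 | 3-fluoro-5,6-dimethoxy-2-(trimethylsilyl)phenyl trifluoromethanesulfonate | COc1cc(F)c([Si](C)(C)C)c(OS(=O)(=O)C(F)(F)F)c1OC | intermediate
12 | 2,4-dimethoxybenzoyl chloride | COc1ccc(C(=O)Cl)c(OC)c1 | starting material
13 | methyl methoxyacetate | COCC(=O)OC | starting material
14 | lithium enolate of methyl methoxyacetate | COC=C(OC)O[Li] | intermediate (not isolated)
15 | methyl 3-(2,4-dimethoxyphenyl)-2-methoxy-3-oxopropanoate (racemic) | COC(C(=O)OC)C(=O)c1ccc(OC)cc1OC | intermediate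
16 | methyl (Z)-3-(2,4-dimethoxyphenyl)-2,3-dimethoxyprop-2-enoate | CO/C(C(=O)OC)=C(\OC)c1ccc(OC)cc1OC | intermediate
17 | (Z)-3-(2,4-dimethoxyphenyl)-2,3-dimethoxyprop-2-enoic acid | CO/C(C(=O)O)=C(\OC)c1ccc(OC)cc1OC | intermediate
18 | 3-fluoro-5,6-dimethoxybenzyne (triple bond C4a–C8a) | COC1=C(OC)C#CC(F)=C1 | intermediate (not isolated)
19 | cesium 2-{[(Z)-3-(2,4-dimethoxyphenyl)-2,3-dimethoxyprop-2-enoyl]oxy}-6-fluoro-3,4-dimethoxybenzen-1-ide (anion at C4a) | CO/C(C(=O)Oc1c(OC)c(OC)cc(F)[c-]1)=C(\OC)c1ccc(OC)cc1OC.[Cs+] | intermediate (not isolated)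
20 | cesium 2-[(Z)-3-(2,4-dimethoxyphenyl)-2,3-dimethoxyprop-2-enoyl]-3-fluoro-5,6-dimethoxyphenolate | CO/C(C(=O)c1c(F)cc(OC)c(OC)c1[O-])=C(\OC)c1ccc(OC)cc1OC.[Cs+] | intermediate (not isolated)
21 | cesium 2-(2,4-dimethoxyphenyl)-5-fluoro-2,3,7,8-tetramethoxy-2H-chromen-4-olate (racemic at C2) | COC1=C([O-])c2c(F)cc(OC)c(OC)c2OC1(OC)c1ccc(OC)cc1OC.[Cs+] | intermediate (not isolated)
22 | 2-(2,4-dimethoxyphenyl)-5-fluoro-3,7,8-trimethoxy-4H-chromen-4-one | COc1ccc(-c2oc3c(OC)c(OC)cc(F)c3c(=O)c2OC)c(OC)c1 | intermediate
23 | 2-(2,4-dimethoxyphenyl)-3,7,8-trimethoxy-5-[2-(methylsulfonyl)ethoxy]-4H-chromen-4-one | COc1ccc(-c2oc3c(OC)c(OC)cc(OCCS(C)(=O)=O)c3c(=O)c2OC)c(OC)c1 | intermediate (not isolated)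
24 | 5-hydroxy-3,7,8,2',4'-pentamethoxyflavone | COc1ccc(-c2oc3c(OC)c(OC)cc(O)c3c(=O)c2OC)c(OC)c1 | target

**Step count**
Total: 10 steps. Longest linear sequence: 7 steps (steps 1–5, 9, 10); the acid branch (steps 6–8) joins at step 9.

**Steps most likely to fail**

1. Step 9 (proposed new method). Three processes may spoil it: carboxylate attack at C4a in competition with C8a, because the two ring A methoxy groups pull against fluorine; protonation of the C4a anion before the acyl shift; and conjugate attack of that anion on the enol-ether carbon instead of the carbonyl. The fallback uses known chemistry, sets out from carbamate 5 and acid chloride 12, and returns to the route at 22. Carbamate 5 is N-silylated and lithiated exactly as in step 4 to give aryllithium 7, which is quenched with N,2-dimethoxy-N-methylacetamide; NaHSO4 work-up should give 3-fluoro-5,6-dimethoxy-2-(methoxyacetyl)phenyl N-isopropylcarbamate F1, with the acyl group fixed at C4a by the metalation. Et2NH/DBU in MeCN removes the carbamate to give 1-(6-fluoro-2-hydroxy-3,4-dimethoxyphenyl)-2-methoxyethan-1-one F2. Acylation with 12 (pyridine, CH2Cl2) gives 3-fluoro-5,6-dimethoxy-2-(methoxyacetyl)phenyl 2,4-dimethoxybenzoate F3. Baker–Venkataraman rearrangement (KOt-Bu, THF) moves the aroyl group to carbon and gives 1-(2,4-dimethoxyphenyl)-3-(6-fluoro-2-hydroxy-3,4-dimethoxyphenyl)-2-methoxypropane-1,3-dione F4. Cyclodehydration (cat. H2SO4, AcOH, 90 °C) closes ring C to 22.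

2. Step 7. Alkylation may occur on the α-carbon instead of the enolate oxygen. The fallback sets out from 15 and returns at 16, replacing enolate alkylation by acetal chemistry. HC(OMe)3 with cat. H2SO4 in MeOH at reflux converts the ketone into methyl 3-(2,4-dimethoxyphenyl)-2,3,3-trimethoxypropanoate F5. KOt-Bu in THF then eliminates methanol from the ester enolate (E1cB) to give 16 as either or both alkene isomers, all of which serve.

3. Step 10. Substitution at C5 may be slow because the para C8 methoxy donates into that carbon, leaving time for alkoxide addition at C2 and opening of the pyranone. The fallback sets out from 22 and returns at 24, unmasking by chelation-controlled dealkylation instead of elimination. NaOMe in MeOH/DMSO at 80 °C (smallest alkoxide, large excess, ring opening reversible in methanol) gives 2-(2,4-dimethoxyphenyl)-3,5,7,8-tetramethoxy-4H-chromen-4-one F6. BCl3 in CH2Cl2 (−78 to 0 °C) then cleaves only the 5-methyl ether, through the six-membered boron chelate with the C4 carbonyl, to give 24.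

**Further compounds**
F1 | step 9 | 3-fluoro-5,6-dimethoxy-2-(methoxyacetyl)phenyl N-isopropylcarbamate | COCC(=O)c1c(F)cc(OC)c(OC)c1OC(=O)NC(C)C
F2 | step 9 | 1-(6-fluoro-2-hydroxy-3,4-dimethoxyphenyl)-2-methoxyethan-1-one | COCC(=O)c1c(F)cc(OC)c(OC)c1O
F3 | step 9 | 3-fluoro-5,6-dimethoxy-2-(methoxyacetyl)phenyl 2,4-dimethoxybenzoate | COCC(=O)c1c(F)cc(OC)c(OC)c1OC(=O)c1ccc(OC)cc1OC
F4 | step 9 | 1-(2,4-dimethoxyphenyl)-3-(6-fluoro-2-hydroxy-3,4-dimethoxyphenyl)-2-methoxypropane-1,3-dione (racemic) | COC(C(=O)c1ccc(OC)cc1OC)C(=O)c1c(F)cc(OC)c(OC)c1O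
F5 | step 7 | methyl 3-(2,4-dimethoxyphenyl)-2,3,3-trimethoxypropanoate (racemic) | COC(C(=O)OC)C(OC)(OC)c1ccc(OC)cc1OC
F6 | step 10 | 2-(2,4-dimethoxyphenyl)-3,5,7,8-tetramethoxy-4H-chromen-4-one | COc1ccc(-c2oc3c(OC)c(OC)cc(OC)c3c(=O)c2OC)c(OC)c1
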